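**Plan**

- Retrosynthesis: the aldehyde oxygen and the two tiglate C–O bonds are removed first (allylic oxidation of a 2-isopropenyl group, itself from dehydration of a 2-(2-hydroxypropan-2-yl) group; esterification with tiglic acid). The O1–C2 bond is then cut to an epoxide and the C3–C3a bond to a phenol plus an epoxy aldehyde.
- Enabling feature: C3a lies ortho to the phenolic oxygen O1 of the benzene ring while the para carbon C5 is blocked by the 1-oxyethyl chain. C3, C2, the vinyl carbon and its CH2 and CHO carbons are one oxidised isoprene (C5) unit. The furan ring is therefore a para-substituted phenol joined through its ortho carbon and its oxygen to a prenol-derived 2,3-epoxy aldehyde.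
- Forward: the phenol (4 steps from 4-hydroxyacetophenone) and the epoxy aldehyde (2 steps from prenol) are joined at C3–C3a by magnesium-templated ortho-hydroxyalkylation. The furan ring then closes at O1–C2 by phenoxide opening of the epoxide, followed by desilylation, double tigloylation, dehydration and allylic oxidation.
- Stereochemistry: the side-chain carbinol (R) comes from Noyori transfer hydrogenation. C2 comes from Katsuki–Sharpless epoxidation (D-(−)-tartrate) and is inverted in the ring closure. C3 comes from chelation-controlled addition to the epoxy aldehyde, which after inversion at C2 gives the trans ring. The (E)-ester geometry comes from tiglic acid.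

Key step: step 7

Assumption: locants follow 2,3-dihydro-1-benzofuran numbering (O1, C2, C3, C3a, C4–C7, C7a); the target is read as the trans-(2R,3S) ring with a (1R)-1-(tigloyloxy)ethyl group at C5; aldehyde 8 is volatile and is carried into step 7 as a dried CH2Cl2 solution of known titre.

**Route**

Step 1
Reactants: 1 4-hydroxyacetophenone
Product: 2 4-(tert-butyldimethylsilyloxy)acetophenone
Conditions: TBSCl, imidazole, DMF, rt
Reagents that add atoms: tert-butyldimethylsilyl chloride, C[Si](C)(Cl)C(C)(C)C
Why: Standard silyl ether formation at the acidic phenol, which keeps a free phenoxide out of the transfer hydrogenation and makes the ketone an ordinary para-alkoxy acetophenone.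

Step 2
Reactants: 2 4-(tert-butyldimethylsilyloxy)acetophenone
Product: 3 (1R)-1-[4-(tert-butyldimethylsilyloxy)phenyl]ethanol
Conditions: RuCl[(R,R)-TsDPEN](p-cymene) (1 mol %), HCO2H/Et3N (5:2), 30 °C
Reagents that add atoms: none
Why: Noyori asymmetric transfer hydrogenation of an aryl methyl ketone, in which the (R,R)-diamine complex passes hydride and proton through its six-membered outer-sphere transition state to the carbonyl face that gives the (R)-carbinol.

Step 3
Reactants: 3 (1R)-1-[4-(tert-butyldimethylsilyloxy)phenyl]ethanol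
Product: 4 tert-butyl{4-[(1R)-1-(tert-butyldimethylsilyloxy)ethyl]phenoxy}dimethylsilane
Conditions: TBSCl, imidazole, DMF, rt
Reagents that add atoms: tert-butyldimethylsilyl chloride, C[Si](C)(Cl)C(C)(C)C
Why: Routine silylation of a secondary alcohol at oxygen, so the benzylic stereocentre is retained.

Step 4
Reactants: 4 tert-butyl{4-[(1R)-1-(tert-butyldimethylsilyloxy)ethyl]phenoxy}dimethylsilane
Product: 5 4-[(1R)-1-(tert-butyldimethylsilyloxy)ethyl]phenol
Conditions: Cs2CO3 (0.5 equiv), DMF/H2O (10:1), rt
Reagents that add atoms: none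
Why: Chemoselective desilylation, because attack of carbonate or hydroxide at silicon expels the much better phenoxide leaving group, so the aryl silyl ether falls while the alkyl silyl ether and the stereocentre stay.

Step 5
Reactants: 6 3-methylbut-2-en-1-ol
Product: 7 [(2R)-3,3-dimethyloxiran-2-yl]methanol
Conditions: Ti(Oi-Pr)4 (5 mol %), D-(−)-diethyl tartrate (7 mol %), anhydrous t-BuOOH, 4 Å molecular sieves, CH2Cl2, −20 °C; non-aqueous work-up, distillation
Reagents that add atoms: tert-butyl hydroperoxide, CC(C)(C)OO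
Why: Katsuki–Sharpless asymmetric epoxidation, in which the titanium tartrate complex binds the allylic alkoxide and the peroxide and delivers oxygen to one face of the alkene, D-(−)-tartrate giving the (R)-epoxy alcohol (the mirror image of the (2S) series that L-(+)-tartrate gives with primary allylic alcohols of this kind).

Step 6
Reactants: 7 [(2R)-3,3-dimethyloxiran-2-yl]methanol
Product: 8 (2S)-3,3-dimethyloxirane-2-carbaldehyde
Conditions: SO3·pyridine, DMSO, i-Pr2NEt, CH2Cl2, 0 °C
Reagents that add atoms: none
Why: Parikh–Doering (activated DMSO) oxidation runs cold and non-acidic, which spares the epoxide, and an oxiranyl α-carbon enolises with difficulty, so the stereocentre should survive (the descriptor changes from R to S only because CHO outranks the ring carbon).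

Step 7
Reactants: 5 4-[(1R)-1-(tert-butyldimethylsilyloxy)ethyl]phenol; 8 (2S)-3,3-dimethyloxirane-2-carbaldehyde
Product: 10 2-{(S)-[(2R)-3,3-dimethyloxiran-2-yl](hydroxy)methyl}-4-[(1R)-1-(tert-butyldimethylsilyloxy)ethyl]phenol, via chloromagnesium phenoxide 9 (not isolated)
Conditions: 5 (1.2 equiv), i-PrMgCl (1.2 equiv, Et2O), 0 °C; solvent exchanged for CH2Cl2; 8 (1.0 equiv), −20 °C to rt; aq NH4Cl
Reagents that add atoms: none
Why: The magnesium held on the phenoxide oxygen of 9 binds the aldehyde oxygen, and the ortho carbon attacks the carbonyl through a six-membered cyclic transition state, after which loss of the ortho proton restores the arene and leaves the C3–C3a bond and the C3 carbinol. The closest known reaction type is the ortho-specific hydroxyalkylation of magnesium phenoxides with chiral α-oxygenated aldehydes in non-coordinating solvents, a metal-templated Friedel–Crafts (aldol-type) reaction; an oxiranyl aldehyde is a new member of that aldehyde class. No ring is closed in this step. The new stereocentre C3 is controlled by the epoxide stereocentre: two-point binding of the carbonyl and epoxide oxygens to the same magnesium fixes the aldehyde conformation, and the arene adds to the face away from the dimethyl-substituted epoxide carbon, giving the (S)-carbinol (syn adduct). The step needs ortho regioselectivity, which the metal template and the blocked para carbon C5 secure, and mono-alkylation, which the slight excess of phenoxide favours. It also needs the epoxide to survive, for which the counter-ion is chloride (bromide or iodide would open the epoxide), the medium is ether-free and the reaction is started cold.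

Step 8
Reactants: 10 2-{(S)-[(2R)-3,3-dimethyloxiran-2-yl](hydroxy)methyl}-4-[(1R)-1-(tert-butyldimethylsilyloxy)ethyl]phenol
Product: 11 (2S,3S)-5-[(1R)-1-(tert-butyldimethylsilyloxy)ethyl]-2-(2-hydroxypropan-2-yl)-2,3-dihydro-1-benzofuran-3-ol
Conditions: K2CO3, MeOH, rt
Reagents that add atoms: none
Why: Intramolecular Williamson-type epoxide opening, in which carbonate deprotonates only the phenol (so no Payne rearrangement through a C3 alkoxide) and phenoxide O1 attacks the less substituted epoxide carbon C2 from the back in a 5-exo-tet closure, inverting C2 and placing the 2-hydroxypropan-2-yl group trans to the C3 hydroxyl.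

Step 9
Reactants: 11 (2S,3S)-5-[(1R)-1-(tert-butyldimethylsilyloxy)ethyl]-2-(2-hydroxypropan-2-yl)-2,3-dihydro-1-benzofuran-3-ol
Product: 12 (2S,3S)-5-[(1R)-1-hydroxyethyl]-2-(2-hydroxypropan-2-yl)-2,3-dihydro-1-benzofuran-3-ol
Conditions: Bu4NF, THF, 0 °C to rt
Reagents that add atoms: none
Why: Fluoride-driven desilylation cleaves the Si–O bond only, so the benzylic stereocentre is retained and the triol is freed for esterification.

Step 10
Reactants: 12 (2S,3S)-5-[(1R)-1-hydroxyethyl]-2-(2-hydroxypropan-2-yl)-2,3-dihydro-1-benzofuran-3-ol; 13 tiglic acid [(2E)-2-methylbut-2-enoic acid]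
Product: 14 (1R)-1-[(2S,3S)-2-(2-hydroxypropan-2-yl)-3-{[(2E)-2-methylbut-2-enoyl]oxy}-2,3-dihydro-1-benzofuran-5-yl]ethyl (2E)-2-methylbut-2-enoate
Conditions: 13 (3 equiv), DCC, DMAP, CH2Cl2, 0 °C to rt
Reagents that add atoms: none
Why: Steglich esterification acylates both secondary hydroxyls at oxygen (retention at C3 and at the side-chain carbinol) while the hindered tertiary hydroxyl stays free, and the (E)-geometry of the acid is not disturbed under these neutral conditions.

Step 11
Reactants: 14 (1R)-1-[(2S,3S)-2-(2-hydroxypropan-2-yl)-3-{[(2E)-2-methylbut-2-enoyl]oxy}-2,3-dihydro-1-benzofuran-5-yl]ethyl (2E)-2-methylbut-2-enoate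
Product: 15 (1R)-1-[(2R,3S)-3-{[(2E)-2-methylbut-2-enoyl]oxy}-2-(prop-1-en-2-yl)-2,3-dihydro-1-benzofuran-5-yl]ethyl (2E)-2-methylbut-2-enoate
Conditions: Burgess reagent (MeO2CN–SO2–NEt3 inner salt), toluene, 50 °C
Reagents that add atoms: none
Why: Burgess dehydration is a syn (Ei) elimination that should take a methyl hydrogen (six are available, against one C2–H whose removal would give a strained enol ether) and form the isopropenyl group, as is usual for hydroxyisopropyl dihydrobenzofurans; C2 is untouched (its descriptor becomes R by priority only).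

Step 12
Reactants: 15 (1R)-1-[(2R,3S)-3-{[(2E)-2-methylbut-2-enoyl]oxy}-2-(prop-1-en-2-yl)-2,3-dihydro-1-benzofuran-5-yl]ethyl (2E)-2-methylbut-2-enoate
Product: 16 (1R)-1-[(2R,3S)-2-(3-hydroxyprop-1-en-2-yl)-3-{[(2E)-2-methylbut-2-enoyl]oxy}-2,3-dihydro-1-benzofuran-5-yl]ethyl (2E)-2-methylbut-2-enoate
Conditions: SeO2 (0.3 equiv), t-BuOOH, CH2Cl2, rt
Reagents that add atoms: selenium dioxide, O=[Se]=O (oxygen carrier); tert-butyl hydroperoxide, CC(C)(C)OO (terminal oxygen source)
Why: Riley allylic oxidation (ene reaction followed by [2,3]-sigmatropic shift) should take place at the electron-rich 1,1-disubstituted alkene and its methyl group, as known for 2-isopropenyl dihydrobenzofurans of the rotenoid family, while the electron-poor tiglate alkenes react far more slowly.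

Step 13
Reactants: 16 (1R)-1-[(2R,3S)-2-(3-hydroxyprop-1-en-2-yl)-3-{[(2E)-2-methylbut-2-enoyl]oxy}-2,3-dihydro-1-benzofuran-5-yl]ethyl (2E)-2-methylbut-2-enoate
Product: 17 (1R)-1-[(2R,3S)-3-{[(2E)-2-methylbut-2-enoyl]oxy}-2-(3-oxoprop-1-en-2-yl)-2,3-dihydro-1-benzofuran-5-yl]ethyl (2E)-2-methylbut-2-enoate
Conditions: activated MnO2, CH2Cl2, rt
Reagents that add atoms: none
Why: MnO2 oxidises allylic alcohols selectively to enals under neutral conditions, and nothing else in 16 is oxidisable by it; any 17 already formed in step 12 is combined here.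

**Compound list**

1 | 4-hydroxyacetophenone | CC(=O)c1ccc(O)cc1 | starting material
2 | 4-(tert-butyldimethylsilyloxy)acetophenone | CC(=O)c1ccc(O[Si](C)(C)C(C)(C)C)cc1 | intermediate
3 | (1R)-1-[4-(tert-butyldimethylsilyloxy)phenyl]ethanol | C[C@@H](O)c1ccc(O[Si](C)(C)C(C)(C)C)cc1 | intermediate
4 | tert-butyl{4-[(1R)-1-(tert-butyldimethylsilyloxy)ethyl]phenoxy}dimethylsilane | C[C@@H](O[Si](C)(C)C(C)(C)C)c1ccc(O[Si](C)(C)C(C)(C)C)cc1 | intermediate
5 | 4-[(1R)-1-(tert-butyldimethylsilyloxy)ethyl]phenol | C[C@@H](O[Si](C)(C)C(C)(C)C)c1ccc(O)cc1 | intermediate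
6 | 3-methylbut-2-en-1-ol (prenol) | CC(C)=CCO | starting material
7 | [(2R)-3,3-dimethyloxiran-2-yl]methanol | CC1(C)O[C@@H]1CO | intermediate
8 | (2S)-3,3-dimethyloxirane-2-carbaldehyde | CC1(C)O[C@@H]1C=O | intermediate
9 | chloromagnesium 4-[(1R)-1-(tert-butyldimethylsilyloxy)ethyl]phenoxide | C[C@@H](O[Si](C)(C)C(C)(C)C)c1ccc(O[Mg]Cl)cc1 | intermediate
10 | 2-{(S)-[(2R)-3,3-dimethyloxiran-2-yl](hydroxy)methyl}-4-[(1R)-1-(tert-butyldimethylsilyloxy)ethyl]phenol | CC1(C)O[C@@H]1[C@@H](O)c1cc([C@@H](C)O[Si](C)(C)C(C)(C)C)ccc1O | intermediate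
11 | (2S,3S)-5-[(1R)-1-(tert-butyldimethylsilyloxy)ethyl]-2-(2-hydroxypropan-2-yl)-2,3-dihydro-1-benzofuran-3-ol | CC(C)(O)[C@H]1Oc2ccc([C@@H](C)O[Si](C)(C)C(C)(C)C)cc2[C@@H]1O | intermediate
12 | (2S,3S)-5-[(1R)-1-hydroxyethyl]-2-(2-hydroxypropan-2-yl)-2,3-dihydro-1-benzofuran-3-ol | CC(C)(O)[C@H]1Oc2ccc([C@@H](C)O)cc2[C@@H]1O | intermediate
13 | tiglic acid, (2E)-2-methylbut-2-enoic acid | C/C=C(\C)C(=O)O | starting material
14 | (1R)-1-[(2S,3S)-2-(2-hydroxypropan-2-yl)-3-{[(2E)-2-methylbut-2-enoyl]oxy}-2,3-dihydro-1-benzofuran-5-yl]ethyl (2E)-2-methylbut-2-enoate | CC(C)(O)[C@H]1Oc2ccc([C@@H](C)OC(=O)/C(C)=C/C)cc2[C@@H]1OC(=O)/C(C)=C/C | intermediate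
15 | (1R)-1-[(2R,3S)-3-{[(2E)-2-methylbut-2-enoyl]oxy}-2-(prop-1-en-2-yl)-2,3-dihydro-1-benzofuran-5-yl]ethyl (2E)-2-methylbut-2-enoate | C=C(C)[C@H]1Oc2ccc([C@@H](C)OC(=O)/C(C)=C/C)cc2[C@@H]1OC(=O)/C(C)=C/C | intermediate
16 | (1R)-1-[(2R,3S)-2-(3-hydroxyprop-1-en-2-yl)-3-{[(2E)-2-methylbut-2-enoyl]oxy}-2,3-dihydro-1-benzofuran-5-yl]ethyl (2E)-2-methylbut-2-enoate | C=C(CO)[C@H]1Oc2ccc([C@@H](C)OC(=O)/C(C)=C/C)cc2[C@@H]1OC(=O)/C(C)=C/C | intermediate
17 | (1R)-1-[(2R,3S)-3-{[(2E)-2-methylbut-2-enoyl]oxy}-2-(3-oxoprop-1-en-2-yl)-2,3-dihydro-1-benzofuran-5-yl]ethyl (2E)-2-methylbut-2-enoate (CNP0292799.1) | C=C(C=O)[C@H]1Oc2ccc([C@@H](C)OC(=O)/C(C)=C/C)cc2[C@@H]1OC(=O)/C(C)=C/C | target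

**Step count**

Total steps: 13. Longest linear sequence: 11 steps (steps 1–4 and 7–13, from 4-hydroxyacetophenone); the epoxy aldehyde branch (steps 5 and 6) joins at step 7.

**Steps most likely to fail, with fallbacks**

Step 7. The aldehyde may react through an open, non-chelated arrangement, so that the arene adds to the other carbonyl face and the anti adduct predominates, or the chloromagnesium unit may open the epoxide before the C–C bond forms. The fallback gives up chelation control and corrects C3 afterwards by an SN2 esterification. From 5, Ti(Oi-Pr)4 in toluene with removal of propan-2-ol would give the triisopropoxytitanium phenoxide F1. This halide-free, weakly chelating phenoxide is expected to add ortho-selectively to 8 through the open arrangement and give mainly the C3-epimeric (anti) adduct F2. K2CO3 in MeOH would close F2 to the cis-dihydrobenzofuranol F3. A Mitsunobu esterification of F3 with 13 (PPh3, DIAD, toluene, 0 °C) would invert C3 and give the trans C3 tiglate F4; the tertiary hydroxyl does not react. HF·pyridine in THF would remove the silyl group without acyl migration to give the hydroxy ester F5, and Steglich esterification of F5 with 13 comes back to the route at 14. Any syn adduct 10 formed alongside goes on through steps 8–10, so both C3 epimers converge on 14.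

Step 11. The tertiary centre may ionise instead of undergoing clean syn elimination, with participation of the neighbouring C3 tiglate carbonyl (acyl transfer) or loss of tiglic acid and aromatisation to the benzofuran; elimination toward C2 is a further leak. The fallback moves the dehydration ahead of the esterification, onto a substrate without acyloxy groups. From 11, TBSOTf and 2,6-lutidine (CH2Cl2, −78 °C) would silylate the C3 hydroxyl and give the bis-silyl ether F6. Burgess dehydration of F6 would give the isopropenyl bis-silyl ether F7. Bu4NF would remove both silyl groups to give the isopropenyl diol F8, and Steglich esterification of F8 with 13, now with no tertiary hydroxyl present, comes back to the route at 15.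

Step 12. Competing ene oxidation at the allylic methyl groups of the two tiglates or at C2–H, over-oxidation, and acid-promoted loss of the benzylic esters on long exposure to selenous acid may erode the step. The fallback replaces the selenium ene oxidation by chlorination and N-oxide oxidation. From 15, ene-type allylic chlorination with NaOCl and CeCl3·7H2O (CH2Cl2/H2O, 0 °C), which attacks only the electron-rich 1,1-disubstituted alkene, would give the allylic chloride F9. Ganem oxidation of F9 (4-methylmorpholine N-oxide, NaI cat., MeCN, rt to 50 °C) would turn the chloromethyl group into the aldehyde and come back to the route at 17, bypassing 16.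

**Further compounds**

F1 | step 7 | triisopropoxytitanium 4-[(1R)-1-(tert-butyldimethylsilyloxy)ethyl]phenoxide | C[C@@H](O[Si](C)(C)C(C)(C)C)c1ccc(O[Ti](OC(C)C)(OC(C)C)OC(C)C)cc1
F2 | step 7 | 2-{(R)-[(2R)-3,3-dimethyloxiran-2-yl](hydroxy)methyl}-4-[(1R)-1-(tert-butyldimethylsilyloxy)ethyl]phenol | CC1(C)O[C@@H]1[C@H](O)c1cc([C@@H](C)O[Si](C)(C)C(C)(C)C)ccc1O
F3 | step 7 | (2S,3R)-5-[(1R)-1-(tert-butyldimethylsilyloxy)ethyl]-2-(2-hydroxypropan-2-yl)-2,3-dihydro-1-benzofuran-3-ol | CC(C)(O)[C@H]1Oc2ccc([C@@H](C)O[Si](C)(C)C(C)(C)C)cc2[C@H]1O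
F4 | step 7 | (2S,3S)-5-[(1R)-1-(tert-butyldimethylsilyloxy)ethyl]-2-(2-hydroxypropan-2-yl)-2,3-dihydro-1-benzofuran-3-yl (2E)-2-methylbut-2-enoate | CC(C)(O)[C@H]1Oc2ccc([C@@H](C)O[Si](C)(C)C(C)(C)C)cc2[C@@H]1OC(=O)/C(C)=C/C
F5 | step 7 | (2S,3S)-5-[(1R)-1-hydroxyethyl]-2-(2-hydroxypropan-2-yl)-2,3-dihydro-1-benzofuran-3-yl (2E)-2-methylbut-2-enoate | CC(C)(O)[C@H]1Oc2ccc([C@@H](C)O)cc2[C@@H]1OC(=O)/C(C)=C/C
F6 | step 11 | 2-[(2S,3S)-3-(tert-butyldimethylsilyloxy)-5-[(1R)-1-(tert-butyldimethylsilyloxy)ethyl]-2,3-dihydro-1-benzofuran-2-yl]propan-2-ol | CC(C)(O)[C@H]1Oc2ccc([C@@H](C)O[Si](C)(C)C(C)(C)C)cc2[C@@H]1O[Si](C)(C)C(C)(C)C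
F7 | step 11 | tert-butyl{[(2R,3S)-5-[(1R)-1-(tert-butyldimethylsilyloxy)ethyl]-2-(prop-1-en-2-yl)-2,3-dihydro-1-benzofuran-3-yl]oxy}dimethylsilane | C=C(C)[C@H]1Oc2ccc([C@@H](C)O[Si](C)(C)C(C)(C)C)cc2[C@@H]1O[Si](C)(C)C(C)(C)C
F8 | step 11 | (2R,3S)-5-[(1R)-1-hydroxyethyl]-2-(prop-1-en-2-yl)-2,3-dihydro-1-benzofuran-3-ol | C=C(C)[C@H]1Oc2ccc([C@@H](C)O)cc2[C@@H]1O
F9 | step 12 | (1R)-1-[(2R,3S)-2-(3-chloroprop-1-en-2-yl)-3-{[(2E)-2-methylbut-2-enoyl]oxy}-2,3-dihydro-1-benzofuran-5-yl]ethyl (2E)-2-methylbut-2-enoate | C=C(CCl)[C@H]1Oc2ccc([C@@H](C)OC(=O)/C(C)=C/C)cc2[C@@H]1OC(=O)/C(C)=C/C
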